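Assumption: the SMILES carries no stereodescriptor and the molecule has no stereocentre, so the hindered 6,8'' biaryl axis is made without control (racemate); apigenin and acacetin are taken as bought catalogue compounds.

**Retrosynthetic overview**
1. No ring is formed in the route: both flavone ring systems are bought intact, as apigenin 1 (methylated to trimethyl ether 2) and acacetin 3.
2. The key disconnection is the C6–C8'' biaryl bond, which joins two carbons that are both innately nucleophilic (each ortho/para to ring oxygens).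
3. Polarity at C6 of the acacetin half is inverted by converting 3 into the C6 phenyliodonio phenolate 4, an aryl-cation (vinylogous enolonium) equivalent; with Rh2(OAc)4 it arylates C8 of 2 to give biflavone 5.
4. The last step is peri-selective 5''-O-demethylation of 5 to the target 6; the 5''-O-methyl is carried only to steer the coupling to C8''.

**Route**

Step 1
Reactants: 1 apigenin (5,7,4'-trihydroxyflavone)
Product: 2 5,7,4'-trimethoxyflavone (apigenin trimethyl ether)
Conditions: Me2SO4 (4.5 equiv), K2CO3 (6 equiv), acetone, reflux, 24 h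
Reagents that add atoms: dimethyl sulfate, COS(=O)(=O)OC
Why: Williamson O-methylation; excess reagent and prolonged reflux also methylate the hydrogen-bonded 5-OH, as is routine for permethylating flavones.

Step 2
Reactants: 3 acacetin (5,7-dihydroxy-4'-methoxyflavone)
Product: 4 5-hydroxy-2-(4-methoxyphenyl)-4-oxo-6-(phenyliodonio)-4H-chromen-7-olate (inner salt; PhI+ on C6, between O5 and O7)
Conditions: PhI(OAc)2 (1.05 equiv), KOH (2.0 equiv), MeOH, 0 °C, 2 h, dark; pour into ice-water, filter, dry in vacuo, use at once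
Reagents that add atoms: (diacetoxyiodo)benzene, CC(=O)OI(OC(C)=O)c1ccccc1
Why: Electrophilic substitution by trivalent iodine on the ring A phenoxide at the carbon flanked by both hydroxyls (C6, the site NIS also iodinates in 5,7-dihydroxyflavones), followed by loss of the second acetate, gives the acyl-stabilised iodonium phenolate, as is known for 4-acylresorcinols (iodonium ylide formation).

Step 3
Reactants: 4 5-hydroxy-2-(4-methoxyphenyl)-4-oxo-6-(phenyliodonio)-4H-chromen-7-olate; 2 5,7,4'-trimethoxyflavone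
Product: 5 5,7-dihydroxy-5'',7'',4',4'''-tetramethoxy-6,8''-biflavone, i.e. 5,7-dihydroxy-2-(4-methoxyphenyl)-6-[5,7-dimethoxy-2-(4-methoxyphenyl)-4-oxo-4H-chromen-8-yl]-4H-chromen-4-one (racemic axis)
Conditions: 2 (3 equiv), Rh2(OAc)4 (2 mol %), CH2Cl2/(CF3)2CHOH 9:1, 4 added in portions, 35 °C, dark, N2; excess 2 recovered on silica
Reagents that add atoms: none
Why: Proposed new method: dirhodium tetraacetate displaces PhI from the ylidic C6 of 4 to give a rhodium-bound quinoid carbene, which is an aryl-cation (vinylogous enolonium) equivalent at C6; it is attacked Friedel–Crafts fashion by C8 of 2, the most nucleophilic and least hindered ring A position of 5,7-dimethoxyflavones (the site of their iodination), and proton transfer then re-aromatises both rings and releases the catalyst; the closest known reaction types are the Rh2- and gold-catalysed C–H arylation of trimethoxybenzene-type arenes with ortho-quinone diazides and with iodonium ylides of cyclic 1,3-diones, and the photochemical arylation of arenes by iodonium phenolates; no stereocentre is formed and the axis is racemic.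

Step 4
Reactants: 5 5,7-dihydroxy-5'',7'',4',4'''-tetramethoxy-6,8''-biflavone
Product: 6 5,7,5''-trihydroxy-7'',4',4'''-trimethoxy-6,8''-biflavone (agathisflavone 7'',4',4'''-trimethyl ether, CNP0146326.0)
Conditions: BCl3 (1 M in CH2Cl2, 5 equiv), CH2Cl2, −78 → 0 °C, 2 h; ice-water quench
Reagents that add atoms: none
Why: Chelation-controlled Lewis-acid ether cleavage: BCl3 bridges the C4''=O and the peri 5''-OMe in a six-membered chelate so chloride removes only that methyl, while the unchelated 7''-, 4'- and 4'''-OMe groups survive at or below 0 °C and the free 5- and 7-OH are only borylated and released on work-up.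

**Compound list**
1 | apigenin (5,7,4'-trihydroxyflavone) | Oc1ccc(cc1)-c1cc(=O)c2c(O)cc(O)cc2o1 | starting material
2 | 5,7,4'-trimethoxyflavone | COc1ccc(cc1)-c1cc(=O)c2c(OC)cc(OC)cc2o1 | intermediate
3 | acacetin (5,7-dihydroxy-4'-methoxyflavone) | COc1ccc(cc1)-c1cc(=O)c2c(O)cc(O)cc2o1 | starting material
4 | 5-hydroxy-2-(4-methoxyphenyl)-4-oxo-6-(phenyliodonio)-4H-chromen-7-olate | COc1ccc(cc1)-c1cc(=O)c2c(O)c([I+]c3ccccc3)c([O-])cc2o1 | intermediate
5 | 5,7-dihydroxy-5'',7'',4',4'''-tetramethoxy-6,8''-biflavone (racemic axis) | COc1ccc(cc1)-c1cc(=O)c2c(O)c(-c3c(OC)cc(OC)c4c(=O)cc(-c5ccc(OC)cc5)oc34)c(O)cc2o1 | intermediate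
6 | 5,7,5''-trihydroxy-7'',4',4'''-trimethoxy-6,8''-biflavone (no stereodescriptor, as in the given SMILES) | COc1ccc(cc1)-c1cc(=O)c2c(O)c(-c3c(OC)cc(O)c4c(=O)cc(-c5ccc(OC)cc5)oc34)c(O)cc2o1 | target

**Step count and risk**

Total steps: 4. Longest linear sequence: 3 steps (3 → 4 → 5 → 6, or 1 → 2 → 5 → 6).

The three steps most likely to fail, most risky first:

Step 3 (carbenoid biaryl coupling). The risks are the thermal 1,4-phenyl shift of 4 to an iodo diaryl ether, O–H insertion, and attack at C6'' instead of C8''. The fallback is a conventional cross-coupling that sets out from 3 and 2 and comes back at 5. Acacetin 3 is iodinated at C6 (NIS, DMF, rt) to 6-iodoacacetin F1, and this is benzylated (BnBr, K2CO3, DMF, 80 °C) to 5,7-bis(benzyloxy)-6-iodo-4'-methoxyflavone F2. In parallel 2 is iodinated at C8 (I2, CF3CO2Ag, CH2Cl2, rt) to 8-iodo-5,7,4'-trimethoxyflavone F3, which is borylated (B2pin2, PdCl2(dppf), KOAc, dioxane, 90 °C) to 5,7,4'-trimethoxyflavone-8-boronic acid pinacol ester F4. Suzuki–Miyaura coupling of F2 with F4 (Pd(OAc)2, SPhos, K3PO4, toluene/H2O, 100 °C) gives 5,7-bis(benzyloxy)-5'',7'',4',4'''-tetramethoxy-6,8''-biflavone F5, and hydrogenolysis (H2, Pd/C, THF/MeOH, rt) returns to 5.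

Step 2 (iodonium phenolate formation). The risks are oxidative methoxylation of ring A by PhI(OAc)2 in methanol, or a zwitterion too labile to handle. The fallback avoids the oxidant by diazo transfer; it sets out from 3 and comes back at 5. Acacetin 3 with 4-acetamidobenzenesulfonyl azide and Et3N (MeCN, 0 °C) gives the quinone diazide 6-diazo-5-hydroxy-2-(4-methoxyphenyl)chromene-4,7(6H)-dione F6. This is decomposed by Rh2(OAc)4 (2 mol %) in the presence of 2 (3 equiv, CH2Cl2, rt) to give 5 with loss of nitrogen.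

Step 4 (selective 5''-O-demethylation). The risks are over-cleavage of other methyl ethers or incomplete reaction on the crowded peri position. The fallback replaces the 5''-methyl by a benzyl group so that no demethylation is needed; it sets out from 1 and comes back at 6. Apigenin 1 is methylated only at the unchelated hydroxyls (Me2SO4 2.2 equiv, K2CO3, acetone, reflux, 4 h) to 5-hydroxy-7,4'-dimethoxyflavone F7, which is benzylated (BnBr, K2CO3, DMF, 80 °C) to 5-benzyloxy-7,4'-dimethoxyflavone F8. Coupling of F8 with 4 under the step 3 conditions gives 5''-benzyloxy-5,7-dihydroxy-7'',4',4'''-trimethoxy-6,8''-biflavone F9, and hydrogenolysis (H2, Pd/C, EtOAc/THF, rt) gives 6.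

**Further compounds**
F1 | step 3 | 6-iodoacacetin (5,7-dihydroxy-6-iodo-4'-methoxyflavone) | COc1ccc(cc1)-c1cc(=O)c2c(O)c(I)c(O)cc2o1
F2 | step 3 | 5,7-bis(benzyloxy)-6-iodo-4'-methoxyflavone | COc1ccc(cc1)-c1cc(=O)c2c(OCc3ccccc3)c(I)c(OCc3ccccc3)cc2o1
F3 | step 3 | 8-iodo-5,7,4'-trimethoxyflavone | COc1ccc(cc1)-c1cc(=O)c2c(OC)cc(OC)c(I)c2o1
F4 | step 3 | 5,7,4'-trimethoxyflavone-8-boronic acid pinacol ester | COc1ccc(cc1)-c1cc(=O)c2c(OC)cc(OC)c(B3OC(C)(C)C(C)(C)O3)c2o1
F5 | step 3 | 5,7-bis(benzyloxy)-5'',7'',4',4'''-tetramethoxy-6,8''-biflavone | COc1ccc(cc1)-c1cc(=O)c2c(OCc3ccccc3)c(-c3c(OC)cc(OC)c4c(=O)cc(-c5ccc(OC)cc5)oc34)c(OCc3ccccc3)cc2o1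
F6 | step 2 | 6-diazo-5-hydroxy-2-(4-methoxyphenyl)chromene-4,7(6H)-dione | COc1ccc(cc1)C1=CC(=O)C2=C(O)C(=[N+]=[N-])C(=O)C=C2O1
F7 | step 4 | 5-hydroxy-7,4'-dimethoxyflavone | COc1ccc(cc1)-c1cc(=O)c2c(O)cc(OC)cc2o1
F8 | step 4 | 5-benzyloxy-7,4'-dimethoxyflavone | COc1ccc(cc1)-c1cc(=O)c2c(OCc3ccccc3)cc(OC)cc2o1
F9 | step 4 | 5''-benzyloxy-5,7-dihydroxy-7'',4',4'''-trimethoxy-6,8''-biflavone | COc1ccc(cc1)-c1cc(=O)c2c(O)c(-c3c(OC)cc(OCc4ccccc4)c4c(=O)cc(-c5ccc(OC)cc5)oc34)c(O)cc2o1
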